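**Plan**
1. Ring A carries C1–OH, C2–CH2Ar, C3–OMe and C5–CH2CH2Ar'. The retrosynthesis raises the diarylmethane CH2 to a ketone, restores the C1 methyl ether, and then cuts both aryl–C(=O) bonds at once, so that the carbonyl carbon is carbon monoxide.
2. This works because that CH2 is a single carbon bonded only to C2 of ring A (between C–OMe and C–OH) and to C1 of the 4-hydroxyphenyl ring. As C=O it lies between two ortho oxygens and can chelate boron, which lets exactly one methyl ether be removed.
3. Further cuts are the C2–I bond (lithiation between the two methoxy groups), the ring A C5–CH2 bond (B-alkyl Suzuki coupling) and the styrene C=C (Wittig).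
4. Forward, no ring is formed. The chain is joined in the order aldehyde → styrene → bibenzyl → aryl iodide → diaryl ketone (ArI + CO + Ar'B(OH)2) → triphenol ketone → diarylmethane.
5. The target has no stereocentre and no stereogenic double bond, so nothing has to be set; the one transient carbinol centre in the last step is erased.

Key step: step 4

Assumption: the target is achiral, so the compound as drawn is the required single form. The phenols are carried as isopropyl ethers, which are inert to n-BuLi and to Pd/base and are removed by BCl3 without loss of unchelated methyl ethers. Compounds 1, 3, 8 and 9 are taken as commercial.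

**Route**

Step 1
Reactants: 1 3-isopropoxybenzaldehyde
Product: 2 1-ethenyl-3-isopropoxybenzene (3-isopropoxystyrene)
Conditions: Ph3PCH3Br, KOtBu, THF, 0 °C → rt
Reagents that add atoms: methyltriphenylphosphonium bromide, C[P+](c1ccccc1)(c1ccccc1)c1ccccc1.[Br-]
Why: Wittig methylenation of an aromatic aldehyde with the non-stabilised ylide is reliable, and the isopropyl ether is inert to the base.

Step 2
Reactants: 2 1-ethenyl-3-isopropoxybenzene; 3 1-bromo-3,5-dimethoxybenzene
Product: 5 1-[2-(3-isopropoxyphenyl)ethyl]-3,5-dimethoxybenzene, via B-alkyl-9-BBN borane 4 (not isolated)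
Conditions: 9-BBN (0.5 M in THF), 0 °C → rt; then 3, PdCl2(dppf) (3 mol %), 3 M aq. NaOH, THF, 65 °C
Reagents that add atoms: 9-borabicyclo[3.3.1]nonane, B1C2CCCC1CCC2 (its atoms are held in intermediate 4 only)
Why: The bulky borane should add anti-Markovnikov to the styrene, placing boron on the terminal carbon, and the primary alkyl-9-BBN then undergoes B-alkyl Suzuki–Miyaura coupling with the aryl bromide to form the sp3–sp2 bond of the bibenzyl.

Step 3
Reactants: 5 1-[2-(3-isopropoxyphenyl)ethyl]-3,5-dimethoxybenzene
Product: 7 2-iodo-5-[2-(3-isopropoxyphenyl)ethyl]-1,3-dimethoxybenzene, via aryllithium 6 (not isolated)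
Conditions: n-BuLi (1.2 equiv), THF, 0 °C → rt; then I2 in THF, −78 °C → rt; aq. Na2S2O3 work-up
Reagents that add atoms: iodine, II; n-butyllithium, [Li]CCCC (lithium is held in intermediate 6 only)
Why: Directed ortho-metalation: the C–H between the two methoxy groups is the most acidic ring position (double coordination and induction), so deprotonation should occur there and not next to the single isopropoxy group, and iodine traps the aryllithium; electrophilic iodination would instead go ortho to the alkyl chain.

Step 4
Reactants: 7 2-iodo-5-[2-(3-isopropoxyphenyl)ethyl]-1,3-dimethoxybenzene; 8 carbon monoxide; 9 4-isopropoxyphenylboronic acid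
Product: 10 {2,6-dimethoxy-4-[2-(3-isopropoxyphenyl)ethyl]phenyl}(4-isopropoxyphenyl)methanone
Conditions: PEPPSI-IPr (3 mol %), Cs2CO3 (3 equiv), CO (balloon), PhCl, 80 °C
Reagents that add atoms: carbon monoxide (compound 8), [C-]#[O+]
Why: Carbonylative Suzuki–Miyaura coupling: the Pd(0)–NHC species inserts into the C–I bond of 7, CO coordinates and migrates to give an aroylpalladium(II) iodide, the caesium boronate of 9 transfers its aryl group, and reductive elimination releases the diaryl ketone, so both aryl–carbonyl bonds of the later diarylmethane carbon form in one operation. The closest known reaction type is the palladium–NHC-catalysed carbonylative coupling of di-ortho-substituted aryl iodides with arylboronic acids to hindered benzophenones. No ring is closed and no stereocentre is created. The selectivity needed is CO insertion ahead of direct transmetalation, which would give the biaryl; the two methoxy groups flanking palladium slow transmetalation at the arylpalladium stage, migration to CO relieves that crowding, and the bulky IPr ligand under a CO atmosphere reinforces the preference. Both phenols are masked as isopropyl ethers, so no oxygen nucleophile can intercept the aroylpalladium as an ester.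

Step 5
Reactants: 10 {2,6-dimethoxy-4-[2-(3-isopropoxyphenyl)ethyl]phenyl}(4-isopropoxyphenyl)methanone
Product: 11 {2-hydroxy-4-[2-(3-hydroxyphenyl)ethyl]-6-methoxyphenyl}(4-hydroxyphenyl)methanone
Conditions: BCl3 (1 M in CH2Cl2, 6 equiv), CH2Cl2, −78 → 0 °C; then H2O
Reagents that add atoms: none
Why: Lewis-acid ether cleavage with BCl3: the secondary isopropyl ethers ionise readily once boron is bound, while among the methyl ethers only one that can close a six-membered boron chelate with the ketone oxygen is cleaved; the two ortho methoxy groups of 10 are equivalent, and once the chelate has formed the carbonyl is occupied, so the second one should stay.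

Step 6
Reactants: 11 {2-hydroxy-4-[2-(3-hydroxyphenyl)ethyl]-6-methoxyphenyl}(4-hydroxyphenyl)methanone
Product: 13 2-(4-hydroxybenzyl)-5-[2-(3-hydroxyphenyl)ethyl]-3-methoxyphenol, via benzhydrol 12 (not isolated)
Conditions: Et3SiH (5 equiv), TFA, CH2Cl2, 0 °C → rt
Reagents that add atoms: none
Why: Ionic hydrogenation: the protonated diaryl ketone is a carbenium ion stabilised by the ortho-OH, ortho-OMe and para-OH groups and takes hydride from the silane to give benzhydrol 12, which re-ionises to a doubly benzylic cation and takes a second hydride; the transient carbinol centre is destroyed and the product is achiral.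

**Compound list**
1 | 3-isopropoxybenzaldehyde | CC(C)Oc1cccc(C=O)c1 | starting material
2 | 1-ethenyl-3-isopropoxybenzene | C=Cc1cccc(OC(C)C)c1 | intermediate
3 | 1-bromo-3,5-dimethoxybenzene | COc1cc(Br)cc(OC)c1 | starting material
4 | 9-[2-(3-isopropoxyphenyl)ethyl]-9-borabicyclo[3.3.1]nonane (not isolated) | CC(C)Oc1cccc(CCB2C3CCCC2CCC3)c1 | intermediate
5 | 1-[2-(3-isopropoxyphenyl)ethyl]-3,5-dimethoxybenzene | COc1cc(CCc2cccc(OC(C)C)c2)cc(OC)c1 | intermediate
6 | {2,6-dimethoxy-4-[2-(3-isopropoxyphenyl)ethyl]phenyl}lithium (not isolated) | COc1cc(CCc2cccc(OC(C)C)c2)cc(OC)c1[Li] | intermediate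
7 | 2-iodo-5-[2-(3-isopropoxyphenyl)ethyl]-1,3-dimethoxybenzene | COc1cc(CCc2cccc(OC(C)C)c2)cc(OC)c1I | intermediate
8 | carbon monoxide | [C-]#[O+] | starting material
9 | 4-isopropoxyphenylboronic acid | CC(C)Oc1ccc(B(O)O)cc1 | starting material
10 | {2,6-dimethoxy-4-[2-(3-isopropoxyphenyl)ethyl]phenyl}(4-isopropoxyphenyl)methanone | COc1cc(CCc2cccc(OC(C)C)c2)cc(OC)c1C(=O)c1ccc(OC(C)C)cc1 | intermediate
11 | {2-hydroxy-4-[2-(3-hydroxyphenyl)ethyl]-6-methoxyphenyl}(4-hydroxyphenyl)methanone | COc1cc(CCc2cccc(O)c2)cc(O)c1C(=O)c1ccc(O)cc1 | intermediate
12 | 2-[hydroxy(4-hydroxyphenyl)methyl]-5-[2-(3-hydroxyphenyl)ethyl]-3-methoxyphenol (racemic, not isolated) | COc1cc(CCc2cccc(O)c2)cc(O)c1C(O)c1ccc(O)cc1 | intermediate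
13 | 2-(4-hydroxybenzyl)-5-[2-(3-hydroxyphenyl)ethyl]-3-methoxyphenol | COc1cc(CCc2cccc(O)c2)cc(O)c1Cc1ccc(O)cc1 | target

**Totals**
Total step count: 6. Longest linear sequence: 6 steps (1 → 2 → 5 → 7 → 10 → 11 → 13).

**Steps most likely to fail**

Step 4. The arylpalladium species may transmetalate before CO inserts and give the biaryl. Oxidative addition into the crowded, electron-rich C–I bond may also stall under CO, or the boronic acid may protodeboronate. The fallback gives up the catalytic three-component union and makes the same ketone by polar addition and oxidation. It sets out from bibenzyl 5: aryllithium 6, generated as in step 3, is added to commercial 4-isopropoxybenzaldehyde (THF, −78 → 0 °C) to give the carbinol {2,6-dimethoxy-4-[2-(3-isopropoxyphenyl)ethyl]phenyl}(4-isopropoxyphenyl)methanol F1. Oxidation of this carbinol with Dess–Martin periodinane or MnO2 in CH2Cl2 returns to the route at ketone 10.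

Step 5. The chelation-controlled loss of one methyl ether may be sluggish, because the doubly ortho-substituted carbonyl is twisted out of the plane of ring A and binds boron poorly. Forcing it may remove both methyl ethers. The fallback separates the two events and removes the methyl group by a different mechanism. It sets out from ketone 10: sodium ethanethiolate in DMF at about 110 °C demethylates by SN2 attack at the methyl carbon of the carbonyl-activated ether and stops after one cleavage because the resulting phenoxide deactivates the ring. This gives {2-hydroxy-6-methoxy-4-[2-(3-isopropoxyphenyl)ethyl]phenyl}(4-isopropoxyphenyl)methanone F2. The two isopropyl ethers are then removed with BCl3 in CH2Cl2 at −78 → 0 °C, conditions under which aryl methyl ethers persist, and the route is rejoined at triphenol ketone 11.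

Step 6. Hydride transfer to the hydrogen-bonded, hindered carbonyl may be slow, and the benzhydryl cation may instead alkylate the electron-rich phenol rings and give oligomers. The fallback replaces ionic hydride transfer with heterogeneous hydrogenolysis. It sets out from ketone 11: H2 (1–4 atm) over Pd/C in acetic acid with a trace of HCl at rt should hydrogenate the ketone to benzhydrol 12 and cleave its doubly benzylic C–O bond, arriving directly at target 13. There are no benzyl ethers or halides to interfere, and this fallback makes no compound outside the list (F0).

**Further compounds**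
F1 | step 4 | {2,6-dimethoxy-4-[2-(3-isopropoxyphenyl)ethyl]phenyl}(4-isopropoxyphenyl)methanol (racemic) | COc1cc(CCc2cccc(OC(C)C)c2)cc(OC)c1C(O)c1ccc(OC(C)C)cc1
F2 | step 5 | {2-hydroxy-6-methoxy-4-[2-(3-isopropoxyphenyl)ethyl]phenyl}(4-isopropoxyphenyl)methanone | COc1cc(CCc2cccc(OC(C)C)c2)cc(O)c1C(=O)c1ccc(OC(C)C)cc1
F0 | step 6 | none | none
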